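The saturated ring B of the tetralin (C1, C2, C3, C4, C4a, C8a) contains a 2,3-dimethylbutane chain whose two ends, C1 and C4, each carry a veratryl ring, so the chain is twofold symmetric once the C1–C8a bond is cut. The key step treats a twofold-symmetric 1,4-diaryl-2,3-dimethylbutane-1,4-diol with acid and a silane: either of the two homotopic benzylic carbons ionises (by way of a temporary tetrahydrofuran ring), the other veratryl ring closes ring B trans to the C2 methyl group, and the surplus benzylic oxygen is reduced away in the same flask. The C2–C3 bond and both methyl-bearing centres come from an auxiliary-controlled oxidative homocoupling of two propionyl enolates.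

Key step: step 5

Remark: tetralin numbering is used throughout (C1 aryl-bearing, C2 and C3 methyl-bearing, C4 methylene, C4a and C8a ring fusion). The target is the all-trans (1S,2S,3R) isomer. The two carbinol centres of the diol precursor are left uncontrolled because the key step destroys both.

Step 1
Reactants: 1 (R)-4-benzyl-3-propanoyl-1,3-oxazolidin-2-one (two molecules)
Product: 3 (2S,3S)-1,4-bis[(4R)-4-benzyl-2-oxo-1,3-oxazolidin-3-yl]-2,3-dimethylbutane-1,4-dione, via lithium Z-enolate 2 (not isolated)
Conditions: LiN(i-Pr)2 (LDA), THF, −78 °C; then TiCl4, −78 °C to rt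
Reagents that add atoms: none
Why: Oxidative homocoupling of an N-acyloxazolidinone enolate: TiCl4 takes over the chelated Z-enolate, tetravalent titanium accepts one electron (becoming trivalent titanium) and the two α-acyl radical units join at their α-carbons, each on the face away from the benzyl group of its auxiliary, so the (R)-auxiliary should give the (2S,3S) dimer, which is separated from minor diastereomers by chromatography or crystallisation.

Step 2
Reactants: 3 (2S,3S)-1,4-bis[(4R)-4-benzyl-2-oxo-1,3-oxazolidin-3-yl]-2,3-dimethylbutane-1,4-dione
Product: 4 S,S'-diethyl (2S,3S)-2,3-dimethylbutanebis(thioate)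
Conditions: EtSH (excess), n-BuLi, THF, 0 °C
Reagents that add atoms: ethanethiol, CCS (used as its lithium salt, made in the flask with n-BuLi)
Why: Thiolate cleavage of an N-acyloxazolidinone: the small, soft lithium thiolate adds to the exocyclic imide carbonyl and expels the oxazolidinone anion, while the excess thiol buffers the medium so that the α-centres should not epimerise and the auxiliary is recovered.

Step 3
Reactants: 4 S,S'-diethyl (2S,3S)-2,3-dimethylbutanebis(thioate); 5 (3,4-dimethoxyphenyl)boronic acid (two molecules)
Product: 6 (2S,3S)-1,4-bis(3,4-dimethoxyphenyl)-2,3-dimethylbutane-1,4-dione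
Conditions: Pd2(dba)3 (cat.), tri(2-furyl)phosphine, copper thiophene-2-carboxylate CuO2C(C4H3S) (CuTC), THF, 50 °C
Reagents that add atoms: none
Why: Liebeskind–Srogl ketone synthesis at both termini: zerovalent palladium inserts into the C–S bond, the monovalent copper carboxylate takes up the thiolate and activates boron for transmetalation without added base, and reductive elimination gives the aryl ketone under neutral conditions that should leave the epimerisable α-centres intact.

Step 4
Reactants: 6 (2S,3S)-1,4-bis(3,4-dimethoxyphenyl)-2,3-dimethylbutane-1,4-dione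
Product: 7 (2S,3S)-1,4-bis(3,4-dimethoxyphenyl)-2,3-dimethylbutane-1,4-diol (mixture of epimers at C1 and C4)
Conditions: LiAlH4, THF, −78 to 0 °C; Rochelle salt work-up
Reagents that add atoms: none
Why: Hydride reduction of the two aryl ketones at low temperature is much faster than enolisation, so C2 and C3 should keep their configuration, and the new carbinol centres may form as any mixture because both are later ionised.

Step 5
Reactants: 7 (2S,3S)-1,4-bis(3,4-dimethoxyphenyl)-2,3-dimethylbutane-1,4-diol
Product: 10 galbulin [(1S,2S,3R)-1-(3,4-dimethoxyphenyl)-6,7-dimethoxy-2,3-dimethyl-1,2,3,4-tetrahydronaphthalene], via tetrahydrofuran 8 (not isolated), via hydroxytetralin 9 (not isolated)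
Conditions: CF3CO2H, Et3SiH, CH2Cl2 (high dilution), −40 °C to rt
Reagents that add atoms: none
Why: Acid ionises a benzylic C–O bond of 7 (in equilibrium with its cyclic ether 8) to a benzylic cation at C1 stabilised by the para methoxy group; the veratryl ring on C4 attacks it through the carbon para to its 3-methoxy group (the future C8a) in an intramolecular Friedel–Crafts alkylation that closes ring B to 9, whose remaining benzylic C4–O bond ionises in turn and is reduced to CH2 by hydride transfer from Et3SiH (ionic hydrogenation). The closest known reactions are the acid-mediated cyclisation of 1,4-diarylbutan-1-ols and 2,5-diaryltetrahydrofurans to 1-aryltetralins and the silane/acid deoxygenation of benzylic alcohols. Ring B closes in the 6-exo-trig mode, the cationic carbon keeping its aryl π-partner outside the new ring. The new C1 centre is controlled by the C2 methyl group: in the chair-like transition state both methyl groups and the C1 aryl group sit equatorial, which should give the all-trans (1S,2S,3R) product, with C2 and C3 carried over unchanged from 3. The step needs ring closure to compete with hydride capture and attack para rather than ortho to methoxy; the twofold symmetry of 7 secures the first, since both benzylic carbons are homotopic and either order of events (cyclise then reduce, or reduce one end then cyclise at the other) converges on 10, only double reduction being unproductive, and the crowded position between chain and methoxy group disfavours the second. High dilution and a modest silane concentration favour the unimolecular closure over bimolecular hydride transfer and oligomerisation.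

Compound list
1 | (R)-4-benzyl-3-propanoyl-1,3-oxazolidin-2-one | CCC(=O)N1[C@H](Cc2ccccc2)COC1=O | starting material
2 | lithium Z-enolate of 1 | C/C=C(\O[Li])N1[C@H](Cc2ccccc2)COC1=O | intermediate (not isolated)
3 | (2S,3S)-1,4-bis[(4R)-4-benzyl-2-oxo-1,3-oxazolidin-3-yl]-2,3-dimethylbutane-1,4-dione | O=C1OC[C@@H](Cc2ccccc2)N1C(=O)[C@@H](C)[C@H](C)C(=O)N1[C@H](Cc2ccccc2)COC1=O | intermediate
4 | S,S'-diethyl (2S,3S)-2,3-dimethylbutanebis(thioate) | CCSC(=O)[C@@H](C)[C@H](C)C(=O)SCC | intermediate
5 | (3,4-dimethoxyphenyl)boronic acid | OB(O)c1ccc(OC)c(OC)c1 | starting material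
6 | (2S,3S)-1,4-bis(3,4-dimethoxyphenyl)-2,3-dimethylbutane-1,4-dione | COc1ccc(cc1OC)C(=O)[C@@H](C)[C@H](C)C(=O)c1ccc(OC)c(OC)c1 | intermediate
7 | (2S,3S)-1,4-bis(3,4-dimethoxyphenyl)-2,3-dimethylbutane-1,4-diol (C1/C4 epimers) | COc1ccc(cc1OC)C(O)[C@@H](C)[C@H](C)C(O)c1ccc(OC)c(OC)c1 | intermediate
8 | (3S,4S)-2,5-bis(3,4-dimethoxyphenyl)-3,4-dimethyloxolane (C2/C5 epimers) | COc1ccc(cc1OC)C1[C@@H](C)[C@H](C)C(c2ccc(OC)c(OC)c2)O1 | intermediate (not isolated)
9 | (2S,3R,4S)-4-(3,4-dimethoxyphenyl)-6,7-dimethoxy-2,3-dimethyl-1,2,3,4-tetrahydronaphthalen-1-ol (C1 epimers) | COc1ccc([C@H]2c3cc(OC)c(OC)cc3C(O)[C@@H](C)[C@@H]2C)cc1OC | intermediate (not isolated)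
10 | galbulin, (1S,2S,3R)-1-(3,4-dimethoxyphenyl)-6,7-dimethoxy-2,3-dimethyl-1,2,3,4-tetrahydronaphthalene | COc1ccc([C@H]2c3cc(OC)c(OC)cc3C[C@@H](C)[C@@H]2C)cc1OC | target

Total step count: 5
Longest linear sequence: 5 steps (from 1)

Steps most likely to fail

Step 5. Hydride capture may overtake ring closure at both benzylic cations, leaving the open chain over-reduced. The C4 cation of the cyclised intermediate may also lose a proton toward C3 before it is reduced, which would erase the C3 centre. The fallback sets out from 7 and comes back at 10; it separates the two events and fixes their order as reduction first. Diol 7 is closed with catalytic p-toluenesulfonic acid in CH2Cl2 to tetrahydrofuran 8, which is isolated. Li in liquid NH3/THF at −78 °C should then cleave only one benzylic C–O bond, because the alkoxide left at the other benzylic carbon is no leaving group. This gives (2S,3R)-1,4-bis(3,4-dimethoxyphenyl)-2,3-dimethylbutan-1-ol F1. BF3·OEt2 in CH2Cl2 at −78 to 0 °C, with no silane present, ionises the single carbinol, and Friedel–Crafts closure should give 10 without a cation ever forming at C4.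

Step 1. The radical union may discriminate the enolate faces poorly, or the enolate may be consumed by protonation instead of coupling. The fallback sets out from 1 and comes back at 4; it builds the C2–C3 bond by an ionic, stereospecific alkylation instead. Lithium enolate 2 is alkylated at −78 °C with ethyl (S)-2-(trifluoromethylsulfonyloxy)propanoate F2, made from ethyl L-lactate with Tf2O and 2,6-lutidine. SN2 inversion at the lactate carbon and auxiliary control at the enolate carbon should give ethyl (2S,3S)-4-[(4R)-4-benzyl-2-oxo-1,3-oxazolidin-3-yl]-2,3-dimethyl-4-oxobutanoate F3. Thiolysis of the imide as in step 2 gives ethyl (2S,3S)-4-(ethylsulfanyl)-2,3-dimethyl-4-oxobutanoate F4, and EtSH/AlMe3 converts the remaining ethyl ester into the second thioester, giving 4.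

Step 3. The second coupling may stall, or the 1,4-diketone may epimerise (or cyclodehydrate to a furan) during the reaction or its work-up. The fallback sets out from 4 and comes back at 7; the aryl groups are added as nucleophiles to aldehydes, so the diketone is never made. Fukuyama reduction of 4 (Et3SiH, Pd/C, acetone, rt) gives (2S,3S)-2,3-dimethylbutanedial F5. This is added crude to commercial 3,4-dimethoxyphenylmagnesium bromide in THF at −78 °C to give diol 7 directly, bypassing 6 and step 4.

Further compounds
F1 | step 5 | (2S,3R)-1,4-bis(3,4-dimethoxyphenyl)-2,3-dimethylbutan-1-ol (C1 epimers) | COc1ccc(cc1OC)C(O)[C@@H](C)[C@H](C)Cc1ccc(OC)c(OC)c1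
F2 | step 1 | ethyl (S)-2-(trifluoromethylsulfonyloxy)propanoate | C[C@H](OS(=O)(=O)C(F)(F)F)C(=O)OCC
F3 | step 1 | ethyl (2S,3S)-4-[(4R)-4-benzyl-2-oxo-1,3-oxazolidin-3-yl]-2,3-dimethyl-4-oxobutanoate | CCOC(=O)[C@@H](C)[C@H](C)C(=O)N1[C@H](Cc2ccccc2)COC1=O
F4 | step 1 | ethyl (2S,3S)-4-(ethylsulfanyl)-2,3-dimethyl-4-oxobutanoate | CCOC(=O)[C@@H](C)[C@H](C)C(=O)SCC
F5 | step 3 | (2S,3S)-2,3-dimethylbutanedial | O=C[C@@H](C)[C@H](C)C=O
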